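**Retrosynthetic overview**
1. Target 9 ⇐ Δ8(17) isomer 8 (radical alkene isomerisation) ⇐ 8α-ol ester 7 (dehydration); the ring-B alkene is unveiled last.
2. 7 ⇐ C15–O ester bond: triol 5 + (R)-2-methylbutanoic acid 6 (primary-selective acylation).
3. 5 ⇐ (13E)-allylic alcohol 4 (Ru–BINAP hydrogenation sets C13) ⇐ 3α-hydroxysclareol 2 (1,3-transposition of the tertiary allylic alcohol).
4. Key disconnection: the C3–O bond. 2 ⇐ (−)-sclareol 1 by direct 3α-selective C–H hydroxylation with a new biocatalyst, which sets C3.
5. Ring order: no ring is built. The trans-decalin with C5, C9 and C10 is taken intact from sclareol, and no C–C bond is made.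

Assumption: the SMILES is read as (13S)-3α-hydroxylabd-7-en-15-yl (2R)-2-methylbutanoate (3R, axial 3α-OH, normal labdane series; 5α-H, 9α-H, 10β-Me), and (−)-sclareol and (R)-2-methylbutanoic acid are bought as catalogue chemicals.

**Route**

Step 1
Reactants: 1 (−)-sclareol
Product: 2 3α-hydroxysclareol [(13R)-labd-14-ene-3α,8α,13-triol]
Conditions: engineered P450-BM3 variant (lysate or E. coli whole cells), NADP+ (cat.), glucose, GDH, air, KPi pH 8.0, 5% DMSO, 25 °C
Reagents that add atoms: dioxygen, O=O
Why: Proposed new method: a P450-BM3 (CYP102A1) variant, evolved from the known 3β-selective sclareol/sclareolide C3-hydroxylase lineage by reshaping the distal pocket (positions 75, 78, 82, 87, 263, 328, 437) so that ring A docks with its methyl-free α-face on the ferryl oxygen while the 8α-OH and the C13 carbinol are held toward the channel entrance (keeping C2 and ring B away), should abstract the axial 3α-H and return OH by radical rebound on the same face with retention, forming the C3–O bond and setting C3 as R; the closest known reaction type is the enzymatic 3β-hydroxylation of sclareol and sclareolide by fungal cultures and P450-BM3 variants, together with mutant-controlled α/β switching in P450-BM3 steroid hydroxylation, whereas 3α-selective hydroxylation of a labdane has not been shown.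

Step 2
Reactants: 2 3α-hydroxysclareol
Product: 4 (13E)-labd-13-ene-3α,8α,15-triol, via 15-O-trimethylsilyl ether 3 (not isolated)
Conditions: Ph3SiOReO3 (2 mol%), BSA (1.2 equiv), Et2O, −50 → 0 °C; then K2CO3 (cat.), MeOH, rt; silica chromatography to geometric purity
Reagents that add atoms: none
Why: Rhenium-oxo-catalysed 1,3-transposition of the tertiary allylic alcohol ([3,3] shift of the allylic perrhenate through a chair with the C12 chain pseudo-equatorial, hence 13E) is driven to the primary isomer because only the primary alkoxide is silylated by BSA, the non-allylic 3α- and 8α-hydroxyls cannot rearrange, and methanolysis frees the 15-OH.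

Step 3
Reactants: 4 (13E)-labd-13-ene-3α,8α,15-triol
Product: 5 (13S)-labdane-3α,8α,15-triol
Conditions: Ru(OAc)2[(R)-BINAP] (1 mol%), H2 (100 atm), MeOH, 20 °C
Reagents that add atoms: none
Why: Noyori Ru–BINAP hydrogenation is directed by the allylic OH, and the (R)-BINAP catalyst adds H2 to the E-alkene with the same facial sense that converts geraniol into (S)-citronellol, so C13 is set as S under catalyst control with the remote ring stereocentres having no say.

Step 4
Reactants: 5 (13S)-labdane-3α,8α,15-triol; 6 (R)-2-methylbutanoic acid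
Product: 7 (13S)-3α,8α-dihydroxylabdan-15-yl (2R)-2-methylbutanoate
Conditions: EDC·HCl (1.2 equiv), DMAP (10 mol%), CH2Cl2, 0 °C
Reagents that add atoms: none
Why: Steglich esterification forms the C15–O ester bond at the unhindered primary alcohol, because the axial neopentyl 3α-OH and the tertiary 8α-OH acylate far more slowly, and catalytic DMAP at 0 °C leaves the α-stereocentre of the acid intact.

Step 5
Reactants: 7 (13S)-3α,8α-dihydroxylabdan-15-yl (2R)-2-methylbutanoate
Product: 8 (13S)-3α-hydroxylabd-8(17)-en-15-yl (2R)-2-methylbutanoate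
Conditions: Martin sulfurane Ph2S[OC(CF3)2Ph]2 (2.0 equiv), CH2Cl2, −50 °C; sat. NaHCO3 quench
Reagents that add atoms: none
Why: Martin sulfurane dehydration removes the tertiary alcohol at −50 °C, where the secondary 3α-OH only exchanges reversibly onto sulfur and is returned on work-up; the equatorial 8α-oxysulfonium group has an anti-periplanar β-hydrogen only on the C17 methyl, so the exocyclic alkene is the main product, and any Δ7 isomer formed by E1 leakage is already 9 and is carried on.

Step 6
Reactants: 8 (13S)-3α-hydroxylabd-8(17)-en-15-yl (2R)-2-methylbutanoate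
Product: 9 (13S)-3α-hydroxylabd-7-en-15-yl (2R)-2-methylbutanoate
Conditions: Co(salen-tBu,tBu)Cl (5 mol%), PhSiH3 (5 mol%), benzene, rt
Reagents that add atoms: none
Why: Cobalt–salen/silane MHAT (radical) alkene isomerisation adds H• reversibly to the terminal CH2 to give the tertiary C8 radical, which returns H• to cobalt from the open C7 rather than from the shielded tertiary C9, giving the trisubstituted Δ7 alkene that is inert to the bulky Co–H, with no stereocentre touched.

**Compound list**
1 | (−)-sclareol [(13R)-labd-14-ene-8α,13-diol] | C=C[C@](C)(O)CC[C@H]1[C@](C)(O)CC[C@H]2C(C)(C)CCC[C@]12C | starting material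
2 | 3α-hydroxysclareol [(13R)-labd-14-ene-3α,8α,13-triol] | C=C[C@](C)(O)CC[C@H]1[C@](C)(O)CC[C@H]2C(C)(C)[C@H](O)CC[C@]12C | intermediate
3 | (13E)-15-(trimethylsilyloxy)labd-13-ene-3α,8α-diol | C[Si](C)(C)OC/C=C(\C)CC[C@H]1[C@](C)(O)CC[C@H]2C(C)(C)[C@H](O)CC[C@]12C | intermediate
4 | (13E)-labd-13-ene-3α,8α,15-triol | OC/C=C(\C)CC[C@H]1[C@](C)(O)CC[C@H]2C(C)(C)[C@H](O)CC[C@]12C | intermediate
5 | (13S)-labdane-3α,8α,15-triol | OCC[C@@H](C)CC[C@H]1[C@](C)(O)CC[C@H]2C(C)(C)[C@H](O)CC[C@]12C | intermediate
6 | (R)-2-methylbutanoic acid | CC[C@@H](C)C(=O)O | starting material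
7 | (13S)-3α,8α-dihydroxylabdan-15-yl (2R)-2-methylbutanoate | CC[C@@H](C)C(=O)OCC[C@@H](C)CC[C@H]1[C@](C)(O)CC[C@H]2C(C)(C)[C@H](O)CC[C@]12C | intermediate
8 | (13S)-3α-hydroxylabd-8(17)-en-15-yl (2R)-2-methylbutanoate | CC[C@@H](C)C(=O)OCC[C@@H](C)CC[C@H]1C(=C)CC[C@H]2C(C)(C)[C@H](O)CC[C@]12C | intermediate
9 | (13S)-3α-hydroxylabd-7-en-15-yl (2R)-2-methylbutanoate | CC[C@@H](C)C(=O)OCC[C@@H](C)CC[C@H]1C(C)=CC[C@H]2C(C)(C)[C@H](O)CC[C@]12C | target

**Totals**
Total step count: 6. Longest linear sequence: 6 steps (1 → 9); acid 6 is bought.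

**Three steps most likely to fail**

Step 1 (proposed new hydroxylation). The variant may not reach useful 3α selectivity, or may give the 3β-alcohol, the ketone or C2 products. The fallback uses known chemistry. It sets out from 1 and comes back at 2. Sclareol is hydroxylated at the equatorial position by the known fungal biotransformation (culture of a strain selected for 3β-hydroxylation) or a known 3β-selective P450-BM3 variant to give 3β-hydroxysclareol F1. Dess–Martin periodinane (NaHCO3, CH2Cl2) then oxidises only the secondary alcohol to 3-oxosclareol F2. L-Selectride (THF, −78 °C) attacks the 4,4-dimethyl ketone from the equatorial direction and gives the axial 3α-alcohol 2. The material made this way also serves as the authentic standard for screening the new enzyme.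

Step 2 (rhenium transposition). The E/Z ratio may be poor, and the perrhenate may ionise so that the free 8α-OH closes a cyclic ether or is dehydrated. The fallback changes to an ester rearrangement with the 8-oxygen masked. It sets out from 2 and comes back at 4. Acetyl chloride/N,N-dimethylaniline (CH2Cl2, rt) gives 3α-hydroxysclareol triacetate F3. PdCl2(MeCN)2 (5 mol%, THF, rt) shifts only the allylic acetate, a reaction precedented on sclareol diacetate, to give (13E)-labd-13-ene-3α,8α,15-triyl triacetate F4, which is purified from any minor geometric isomer. LiAlH4 (THF, 0 °C → rt) removes the three acetates and returns 4.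

Step 5 (dehydration beside a free 3α-OH). The sulfurane may also attack the secondary alcohol, or E1 leakage may give Δ8(9) or rearranged alkenes. The fallback changes to a protected, purely E2 sequence. It sets out from 7 and comes back at 8. TESCl/imidazole (DMF, rt) silylates only the secondary alcohol to give (13S)-8α-hydroxy-3α-(triethylsilyloxy)labdan-15-yl (2R)-2-methylbutanoate F5. SOCl2/pyridine (CH2Cl2, −78 °C) converts the tertiary alcohol into its chlorosulfite, which eliminates toward C17 to give (13S)-3α-(triethylsilyloxy)labd-8(17)-en-15-yl (2R)-2-methylbutanoate F6. HF·pyridine (THF, 0 °C) removes the silyl group and returns 8.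

**Further compounds**
F1 | step 1 | 3β-hydroxysclareol [(13R)-labd-14-ene-3β,8α,13-triol] | C=C[C@](C)(O)CC[C@H]1[C@](C)(O)CC[C@H]2C(C)(C)[C@@H](O)CC[C@]12C
F2 | step 1 | 3-oxosclareol [(13R)-8α,13-dihydroxylabd-14-en-3-one] | C=C[C@](C)(O)CC[C@H]1[C@](C)(O)CC[C@H]2C(C)(C)C(=O)CC[C@]12C
F3 | step 2 | 3α-hydroxysclareol triacetate [(13R)-labd-14-ene-3α,8α,13-triyl triacetate] | C=C[C@](C)(OC(C)=O)CC[C@H]1[C@](C)(OC(C)=O)CC[C@H]2C(C)(C)[C@H](OC(C)=O)CC[C@]12C
F4 | step 2 | (13E)-labd-13-ene-3α,8α,15-triyl triacetate | CC(=O)OC/C=C(\C)CC[C@H]1[C@](C)(OC(C)=O)CC[C@H]2C(C)(C)[C@H](OC(C)=O)CC[C@]12C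
F5 | step 5 | (13S)-8α-hydroxy-3α-(triethylsilyloxy)labdan-15-yl (2R)-2-methylbutanoate | CC[C@@H](C)C(=O)OCC[C@@H](C)CC[C@H]1[C@](C)(O)CC[C@H]2C(C)(C)[C@H](O[Si](CC)(CC)CC)CC[C@]12C
F6 | step 5 | (13S)-3α-(triethylsilyloxy)labd-8(17)-en-15-yl (2R)-2-methylbutanoate | CC[C@@H](C)C(=O)OCC[C@@H](C)CC[C@H]1C(=C)CC[C@H]2C(C)(C)[C@H](O[Si](CC)(CC)CC)CC[C@]12C
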